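The benzene ring of the methoxygramine indole is not brought in ready-made. Its pattern (O on C5', OMe on C7', N on C7a', C4' bonded to C9a; β-carboline locants for the core, primed indole locants for this arene) is read as a 3-alkoxy-5-methoxy-6-chloropyridazine joined through O–C4a–C9a to an alkyne. On heating, the alkyne adds across the diazine and N2 is lost, which forms this benzene ring and the dihydrofuran ring (O, C4a, C9a, C4', C5') in one operation. The precursor is a cis 4a-pyridazinyloxy-9a-alkynyl hexahydro-β-carboline, reached by asymmetric C4a hydroxylation of 2-methyltryptoline, cis acetylide addition and SNAr; chlorine later becomes N1'.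

Key step: step 5

Remark on locants and configuration: in the locants defined above the target is (4aS,9aR), with the C4a oxygen and the C9a aryl carbon cis.

Assumption: the oxaziridine derived from (1S)-camphor-10-sulfonic acid is taken to deliver oxygen to the indole face that gives the 4aS alcohol; if the opposite sense is found, its commercially available enantiomer is used with no other change.

**Step 1**
Reactants: 1 2,3,4,9-tetrahydro-1H-pyrido[3,4-b]indole (tryptoline)
Product: 2 2-methyl-2,3,4,9-tetrahydro-1H-pyrido[3,4-b]indole (2-methyltryptoline)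
Conditions: 37% aq. CH2O, NaBH(OAc)3, AcOH, ClCH2CH2Cl, rt
Reagents that add atoms: formaldehyde, C=O
Why: Reductive amination (iminium formation, then hydride delivery from NaBH(OAc)3) methylates the only basic nitrogen; the indole N–H is not nucleophilic enough to compete and no stereocenter is formed.

**Step 2**
Reactants: 2 2-methyltryptoline
Product: 4 (4aS)-2-methyl-2,3,4,4a-tetrahydro-1H-pyrido[3,4-b]indol-4a-ol (hydroxyindolenine with C9a=N9), via trifluoroacetate salt 3 (not isolated)
Conditions: CF3CO2H (1.05 equiv), CH2Cl2, 0 °C; oxaziridine (1.2 equiv), 0 °C → rt; aq. NaHCO3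
Reagents that add atoms: (8,8-dichlorocamphorylsulfonyl)oxaziridine from (1S)-camphor-10-sulfonic acid, O=S1(=O)C[C@]23CC[C@H](C(Cl)(Cl)[C@]24ON14)C3(C)C
Why: Protonation of N2 shuts off N-oxide formation, so the electrophilic N-sulfonyloxaziridine transfers oxygen to the C4a=C9a enamine bond of the indole (epoxidation-type oxygen transfer, opening to the 3-hydroxy-3H-indole), a known asymmetric hydroxylation of 2,3-disubstituted indoles in which the camphor-derived reagent tells the two faces of the planar indole apart and so sets C4a as S under reagent control.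

**Step 3**
Reactants: 4 (4aS)-hydroxyindolenine; 5 4,4-diethoxybut-1-yne
Product: 7 benzyl (4aS,9aR)-9a-(4,4-diethoxybut-1-yn-1-yl)-4a-hydroxy-2-methyl-1,2,3,4,4a,9a-hexahydro-9H-pyrido[3,4-b]indole-9-carboxylate (OH and alkyne cis), via dilithium amide alkoxide 6 (not isolated)
Conditions: 5 (2.3 equiv), n-BuLi (2.2 equiv), THF, −78 °C; add 4, −78 → −20 °C; CbzCl (1.3 equiv), −78 → 0 °C; H2O
Reagents that add atoms: benzyl chloroformate, O=C(Cl)OCc1ccccc1
Why: 1,2-Addition of a lithium acetylide to the C=N bond of a 3H-indole, helped by the lithium alkoxide formed first at C4a, which chelates N9 and delivers the acetylide to its own face; that face is also the only one giving the cis six/five ring fusion, so C9a should be set as R under control of C4a with alkyne and oxygen cis, and the resulting lithium anilide, far more nucleophilic than the hindered tertiary alkoxide, should take the chloroformate at low temperature before the tertiary amine N2 can be dealkylated.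

**Step 4**
Reactants: 7 N9-benzyloxycarbonyl alkynyl alcohol; 8 3,6-dichloro-4-methoxypyridazine
Product: 9 benzyl (4aS,9aR)-4a-[(6-chloro-5-methoxypyridazin-3-yl)oxy]-9a-(4,4-diethoxybut-1-yn-1-yl)-2-methyl-1,2,3,4,4a,9a-hexahydro-9H-pyrido[3,4-b]indole-9-carboxylate
Conditions: NaH (1.2 equiv), THF/DMF, 0 °C; 8 (1.3 equiv), 0 °C → rt
Reagents that add atoms: none
Why: Nucleophilic aromatic substitution (addition–elimination) by the sodium alkoxide at C6 of the diazine, the chlorine next to the ring C–H, because the other chlorine is shielded and electronically deactivated by the ortho methoxy group; closure of the alkoxide onto the N9 carbamate is excluded since it would need a bridgehead acyl nitrogen, the benzyl carbamate tolerates the base, and no stereocenter is touched.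

**Step 5**
Reactants: 9 pyridazinyl ether with cis alkyne
Product: 11 N9-benzyloxycarbonyl pentacyclic chloroarene, (4aS,9aR): benzene ring fused through C4'–C9a and C5'–O–C4a, with 2,2-diethoxyethyl on C3a', Cl on C7a' and OMe on C7', via diazabicyclooctatriene adduct 10 (not isolated)
Conditions: degassed 1,3,5-triisopropylbenzene (0.01 M), 200 °C, sealed tube
Reagents that add atoms: none
Why: The alkyne adds as the 2π unit across the two nitrogen-flanked carbons of the chloropyridazine (intramolecular inverse-electron-demand [4+2]), forming C4'–C5' and C3a'–C7a' and giving the 2,3-diazabicyclo[2.2.2]octatriene 10, which expels N2 by retro-[4+2] and so gives the benzene ring directly at the arene oxidation level. The closest known reaction type is the thermal cyclisation of 3-(alk-3-ynyloxy)pyridazines to 2,3-dihydrobenzofurans. The benzene ring closes by the cycloaddition/cycloreversion pair, and the dihydrofuran ring (O, C4a, C9a, C4', C5') closes in the same event as the ring fused through the three-atom tether, the only mode the tether length allows, so regiochemistry is not in question. No stereocenter is created, since the bridgeheads of 10 become sp2 and either bridgehead diastereomer gives the same arene; C4a and C9a are not touched. The step needs cycloaddition to outrun O-to-N aryl migration (Smiles type) and ionisation of the tertiary ether. The N9 benzyl carbamate removes the nucleophilic N–H and is stable to base, heat and zerovalent palladium, the cis oxygen and alkyne on adjacent quaternary carbons hold the reacting ends close, and chlorine keeps the diazine electron-poor.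

**Step 6**
Reactants: 11 pentacyclic chloroarene
Product: 14 N9-benzyloxycarbonyl pentacyclic 7'-methoxyindole, (4aS,9aR), C3' unsubstituted, via N-aryl benzophenone imine 12 (not isolated), via aminoaryl acetal 13 (not isolated)
Conditions: Ph2C=NH (1.5 equiv), Pd2(dba)3 (5 mol %), XPhos (12 mol %), Cs2CO3 (2 equiv), toluene, 100 °C; then 2 M aq. HCl, THF, rt; aq. NaHCO3
Reagents that add atoms: benzophenone imine, N=C(c1ccccc1)c1ccccc1
Why: Buchwald–Hartwig amination with benzophenone imine as a compact ammonia equivalent (bulky silylamides couple poorly with a chloride flanked on both sides), using zerovalent palladium with the bulky electron-rich phosphine XPhos to force oxidative addition into the electron-rich C–Cl bond and a carbonate base that spares the carbamate; aqueous acid then hydrolyses imine and acetal, and the freed aniline condenses with the aldehyde carbon (5-exo attack, then loss of ethanol) to close the pyrrole ring of the indole without touching C4a or C9a.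

**Step 7**
Reactants: 14 N9-benzyloxycarbonyl indole
Product: 15 (4aS,9aR) N9–H pentacyclic 7'-methoxyindole (the target lacking its CH2NMe2 group)
Conditions: H2 (1 atm), Pd/C (10 wt % Pd), MeOH, rt
Reagents that add atoms: none
Why: Hydrogenolysis of the benzyl carbamate (O-benzyl cleavage on palladium, then decarboxylation) frees N9–H under neutral conditions that should leave the indole, the aryl ethers and the hindered quaternary benzylic C–O and C–N bonds alone; it is placed before the Mannich step because a gramine C–N bond would itself be open to hydrogenolysis.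

**Step 8**
Reactants: 15 N9–H pentacyclic indole
Product: 16 target, (4aS,9aR), with CH2NMe2 on C3'
Conditions: 40% aq. Me2NH, 37% aq. CH2O, AcOH, 0 °C → rt
Reagents that add atoms: dimethylamine, CNC; formaldehyde, C=O
Why: Mannich reaction in which the iminium ion from dimethylamine and formaldehyde is attacked by C3', the most nucleophilic carbon of the indole, to give the gramine side chain, while any aminal at the hindered N9–H is reversible in acetic acid; no stereocenter is affected.

**Compound list**
1 | 2,3,4,9-tetrahydro-1H-pyrido[3,4-b]indole (tryptoline) | C1Cc2c(CN1)[nH]c1ccccc21 | starting material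
2 | 2-methyl-2,3,4,9-tetrahydro-1H-pyrido[3,4-b]indole | CN1CCc2c(C1)[nH]c1ccccc21 | intermediate
3 | 2-methyl-2,3,4,9-tetrahydro-1H-pyrido[3,4-b]indol-2-ium trifluoroacetate | C[NH+]1CCc2c(C1)[nH]c1ccccc21.[O-]C(=O)C(F)(F)F | intermediate (not isolated)
4 | (4aS)-2-methyl-2,3,4,4a-tetrahydro-1H-pyrido[3,4-b]indol-4a-ol | CN1CC[C@]2(O)c3ccccc3N=C2C1 | intermediate
5 | 4,4-diethoxybut-1-yne | CCOC(CC#C)OCC | starting material
6 | dilithium (4aS,9aR)-9a-(4,4-diethoxybut-1-yn-1-yl)-2-methyl-1,2,3,4,4a,9a-hexahydropyrido[3,4-b]indol-9-id-4a-olate (cis) | CCOC(OCC)CC#C[C@@]12CN(C)CC[C@]1([O-])c1ccccc1[N-]2.[Li+].[Li+] | intermediate (not isolated)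
7 | benzyl (4aS,9aR)-9a-(4,4-diethoxybut-1-yn-1-yl)-4a-hydroxy-2-methyl-1,2,3,4,4a,9a-hexahydro-9H-pyrido[3,4-b]indole-9-carboxylate | CCOC(OCC)CC#C[C@@]12CN(C)CC[C@]1(O)c1ccccc1N2C(=O)OCc1ccccc1 | intermediate
8 | 3,6-dichloro-4-methoxypyridazine | COc1cc(Cl)nnc1Cl | starting material
9 | benzyl (4aS,9aR)-4a-[(6-chloro-5-methoxypyridazin-3-yl)oxy]-9a-(4,4-diethoxybut-1-yn-1-yl)-2-methyl-1,2,3,4,4a,9a-hexahydro-9H-pyrido[3,4-b]indole-9-carboxylate | CCOC(OCC)CC#C[C@@]12CN(C)CC[C@]1(Oc1cc(OC)c(Cl)nn1)c1ccccc1N2C(=O)OCc1ccccc1 | intermediate (key-step precursor)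
10 | 2,3-diazabicyclo[2.2.2]octa-2,5,7-triene adduct of 9 (bridgeheads carry O and Cl; bridgehead configuration left open, either diastereomer gives 11) | COC1=CC23N=NC1(Cl)C(CC(OCC)OCC)=C2[C@@]12CN(C)CC[C@]1(O3)c1ccccc1N2C(=O)OCc1ccccc1 | intermediate (not isolated)
11 | N9-benzyloxycarbonyl (4aS,9aR) pentacyclic chloroarene, 2,2-diethoxyethyl on C3', Cl on C7a', OMe on C7' | COc1cc2c(c(CC(OCC)OCC)c1Cl)[C@@]13CN(C)CC[C@]1(O2)c1ccccc1N3C(=O)OCc1ccccc1 | intermediate (key-step product)
12 | as 11 with N=CPh2 on C7a' in place of Cl | COc1cc2c(c(CC(OCC)OCC)c1N=C(c1ccccc1)c1ccccc1)[C@@]13CN(C)CC[C@]1(O2)c1ccccc1N3C(=O)OCc1ccccc1 | intermediate (not isolated)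
13 | as 11 with NH2 on C7a' in place of Cl | COc1cc2c(c(CC(OCC)OCC)c1N)[C@@]13CN(C)CC[C@]1(O2)c1ccccc1N3C(=O)OCc1ccccc1 | intermediate (not isolated)
14 | N9-benzyloxycarbonyl (4aS,9aR) pentacyclic 7'-methoxyindole, C3' unsubstituted | COc1cc2c(c3cc[nH]c13)[C@@]13CN(C)CC[C@]1(O2)c1ccccc1N3C(=O)OCc1ccccc1 | intermediate
15 | (4aS,9aR) N9–H pentacyclic 7'-methoxyindole, C3' unsubstituted | COc1cc2c(c3cc[nH]c13)[C@@]13CN(C)CC[C@]1(O2)c1ccccc1N3 | intermediate
16 | target, (4aS,9aR), CH2NMe2 on C3' | COc1cc2c(c3c(CN(C)C)c[nH]c13)[C@@]13CN(C)CC[C@]1(O2)c1ccccc1N3 | target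

Total step count: 8. Longest linear sequence: 8 steps (1 → 16); 5 and 8 are purchased.

**Steps most likely to fail**

Step 5. The cycloaddition may be too slow, because the two alkoxy donors make the diazine a weak 4π partner; thermal ionisation and elimination of the tertiary benzylic ether could then win. The fallback makes the diazine electron-poor with an ester in place of chlorine and brings nitrogen in by rearrangement instead of cross-coupling. It sets out from 7 and comes back at 13.
- Commercial methyl 4,6-dichloropyridazine-3-carboxylate (COC(=O)c1nnc(Cl)cc1Cl) with NaOMe (1 equiv, MeOH, 0 °C) should exchange its more reactive C4 chlorine and give methyl 6-chloro-4-methoxypyridazine-3-carboxylate F1.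
- The sodium alkoxide of 7 (NaH, THF, 0 °C) displaces the only remaining chlorine to give the ester-bearing pyridazinyl ether F2.
- Heating (toluene or 1,2-dichlorobenzene, 120–150 °C expected, since acceptor-substituted diazines cyclise more readily) gives, through the bridged diaza adduct F3, the arene methyl ester F4.
- LiOH (THF/MeOH/H2O, 60 °C) gives the carboxylic acid F5, the benzyl carbamate being stable to it.
- Diphenylphosphoryl azide, (PhO)2P(O)N3, with Et3N in toluene gives the acyl azide F6, which on warming to 90 °C undergoes Curtius rearrangement to the aryl isocyanate F7.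
- Aqueous HCl in THF hydrolyses F7 to the aminoaryl acetal 13, which the same acid closes to 14.
- This detour also has only one chlorine on the diazine, so the regiochemical question of step 4 and the cross-coupling of step 6 do not arise.

Step 3. The acetylide may fail to add to the hindered ketimine (competing deprotonation at C1, or base-induced 1,2-shift of the hydroxyindolenine), or the trap may lose chemoselectivity (acylation at oxygen, dealkylation at N2). The fallback separates addition, N-acylation and oxygen protection. It sets out from 4 and comes back at 7.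
- N-(Trimethylsilyl)imidazole in CH2Cl2 gives the trimethylsilyl ether F8.
- The C=N bond of F8, precomplexed with BF3·OEt2 at −78 °C in THF, takes up the lithium acetylide of 5 (alkynylation of a Lewis-acid-activated imine) to give the cis amine F9; cis is expected again because only that face gives the cis ring fusion.
- NaN(SiMe3)2, then benzyl chloroformate, gives the carbamate F10.
- K2CO3 in methanol removes the silyl group and returns 7.

Step 2. Oxygen transfer may show poor facial selectivity, so the alcohol would not be a single enantiomer. The fallback replaces reagent control by resolution. It sets out from 2 and comes back at 4.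
- Salt 3, made from 2 as before, is oxidised with racemic 3-phenyl-2-(phenylsulfonyl)oxaziridine to the racemic hydroxyindolenine F11.
- Its tertiary amine forms diastereomeric 1:1 salts with the O,O'-di-p-toluoyltartaric acid enantiomer that makes the 4aS salt the less soluble one; the hydrogen tartrate of the 4aS base F12 is crystallised to purity.
- Aqueous NaHCO3 cleaves the salt to give 4.

**Further compounds**
F1 | step 5 | methyl 6-chloro-4-methoxypyridazine-3-carboxylate | COC(=O)c1nnc(Cl)cc1OC
F2 | step 5 | benzyl (4aS,9aR)-9a-(4,4-diethoxybut-1-yn-1-yl)-4a-{[5-methoxy-6-(methoxycarbonyl)pyridazin-3-yl]oxy}-2-methyl-1,2,3,4,4a,9a-hexahydro-9H-pyrido[3,4-b]indole-9-carboxylate | CCOC(OCC)CC#C[C@@]12CN(C)CC[C@]1(Oc1cc(OC)c(C(=O)OC)nn1)c1ccccc1N2C(=O)OCc1ccccc1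
F3 | step 5 | 2,3-diazabicyclo[2.2.2]octatriene adduct of F2 (bridgehead configuration left open) | COC1=CC23N=NC1(C(=O)OC)C(CC(OCC)OCC)=C2[C@@]12CN(C)CC[C@]1(O3)c1ccccc1N2C(=O)OCc1ccccc1
F4 | step 5 | as 11 with CO2Me on C7a' in place of Cl | COc1cc2c(c(CC(OCC)OCC)c1C(=O)OC)[C@@]13CN(C)CC[C@]1(O2)c1ccccc1N3C(=O)OCc1ccccc1
F5 | step 5 | as 11 with CO2H on C7a' in place of Cl | COc1cc2c(c(CC(OCC)OCC)c1C(=O)O)[C@@]13CN(C)CC[C@]1(O2)c1ccccc1N3C(=O)OCc1ccccc1
F6 | step 5 | as 11 with C(=O)N3 (acyl azide) on C7a' in place of Cl | COc1cc2c(c(CC(OCC)OCC)c1C(=O)N=[N+]=[N-])[C@@]13CN(C)CC[C@]1(O2)c1ccccc1N3C(=O)OCc1ccccc1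
F7 | step 5 | as 11 with N=C=O on C7a' in place of Cl | COc1cc2c(c(CC(OCC)OCC)c1N=C=O)[C@@]13CN(C)CC[C@]1(O2)c1ccccc1N3C(=O)OCc1ccccc1
F8 | step 3 | (4aS)-2-methyl-4a-(trimethylsilyloxy)-2,3,4,4a-tetrahydro-1H-pyrido[3,4-b]indole | CN1CC[C@]2(O[Si](C)(C)C)c3ccccc3N=C2C1
F9 | step 3 | (4aS,9aR)-9a-(4,4-diethoxybut-1-yn-1-yl)-2-methyl-4a-(trimethylsilyloxy)-2,3,4,4a,9,9a-hexahydro-1H-pyrido[3,4-b]indole (cis) | CCOC(OCC)CC#C[C@@]12CN(C)CC[C@]1(O[Si](C)(C)C)c1ccccc1N2
F10 | step 3 | benzyl (4aS,9aR)-9a-(4,4-diethoxybut-1-yn-1-yl)-2-methyl-4a-(trimethylsilyloxy)-1,2,3,4,4a,9a-hexahydro-9H-pyrido[3,4-b]indole-9-carboxylate | CCOC(OCC)CC#C[C@@]12CN(C)CC[C@]1(O[Si](C)(C)C)c1ccccc1N2C(=O)OCc1ccccc1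
F11 | step 2 | racemic 2-methyl-2,3,4,4a-tetrahydro-1H-pyrido[3,4-b]indol-4a-ol | CN1CCC2(O)c3ccccc3N=C2C1
F12 | step 2 | (4aS)-4a-hydroxy-2-methyl-2,3,4,4a-tetrahydro-1H-pyrido[3,4-b]indol-2-ium hydrogen O,O'-di-p-toluoyltartrate (one tartrate enantiomer, its configuration not encoded in the SMILES) | C[NH+]1CC[C@]2(O)c3ccccc3N=C2C1.OC(=O)C(OC(=O)c1ccc(C)cc1)C(OC(=O)c1ccc(C)cc1)C([O-])=O
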